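The ratio to watch when starting material is fed is the life of the coupling partner against the length of the feed.

| flask | starting material | coupling partner | second substrate | catalyst | remark | time |
|---|---|---|---|---|---|---|
| Saturday's | 0.057 M | 0.0513 M | 0.114 M | 0.57 mM | run made earlier |  |
| Tuesday's | 0.057 M | 0.026 M | 0.114 M | 0.57 mM | run made earlier |  |
| Sunday's | 0.057 M | 0.10 M | 0.114 M | 0.57 mM | run made earlier |  |
| Friday's | 0.057 M | 0.0513 M | 0.17 M | 0.57 mM | run made earlier |  |
| south | 0.057 M (fed, over 25 h) | 0.0513 M | 0.114 M | 0.57 mM | all else is in the flask from the start; the feed brings no volume worth counting | 40 h |
| south-west | 0.057 M | 0.0513 M (in portions, 2, over 25 h) | 0.114 M | 0.57 mM | first portion at the start, last at 25 h | 40 h |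
| west | 0.057 M | 0.0513 M (fed, over 25 h) | 0.114 M | 0.57 mM | all else is in the flask from the start; the feed brings no volume worth counting | 40 h |
| north | 0.057 M | 0.0513 M | 0.114 M | 0.57 mM | everything together at the start | 40 h |

| run | time / h | target / % |
|---|---|---|
| Saturday's | 2.00 | 28.0 |
| Saturday's | 6.00 | 38.2 |
| Saturday's | 12.0 | 39.3 |
| Saturday's | 15.0 | 40.3 |
| Saturday's | 25.0 | 39.7 |
| Saturday's | 30.0 | 39.8 |
| Saturday's | 40.0 | 39.8 |
| Tuesday's | 3.00 | 17.5 |
| Tuesday's | 5.00 | 19.0 |
| Tuesday's | 8.00 | 20.9 |
| Tuesday's | 12.0 | 20.8 |
| Tuesday's | 15.0 | 21.8 |
| Tuesday's | 25.0 | 21.8 |
| Tuesday's | 40.0 | 21.9 |
| Sunday's | 3.00 | 56.3 |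
| Sunday's | 5.00 | 63.9 |
| Sunday's | 8.00 | 67.6 |
| Sunday's | 12.0 | 70.2 |
| Sunday's | 15.0 | 70.2 |
| Sunday's | 25.0 | 71.3 |
| Sunday's | 40.0 | 70.3 |
| Friday's | 3.00 | 28.0 |
| Friday's | 6.00 | 32.2 |
| Friday's | 12.0 | 33.0 |
| Friday's | 20.0 | 32.6 |
| Friday's | 40.0 | 32.4 |

(readings scatter by 0.5 percentage points)

- the best flask by amount of target, in percent of the starting material charged; "all alike" if 1.5 percentage points covers them all (south / south-west / west / north / all alike)
- amount of target at the end, in percent of the starting material charged, south
- amount of target at the end, in percent of the starting material charged, south-west
- amount of target at the end, in percent of the starting material charged, west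
- amount of target at the end, in percent of the starting material charged, north



Two of us argued over these runs from the same reading. Take what the partner did not give as target to have gone to the second substrate. Tuesday's plateau then gives a selectivity factor S = 1.96, the rate of the target step over that of the second-product step at equal substrate amounts. At the charged amounts, S times the starting material roughly equals the second substrate, so the partner divides about equally at the start.

The first chemist held that sharing is the whole story. A slowly arriving partner slows both steps alike, so west and south-west should match north, which repeats Saturday's 39.8%. For south, taking starting material at half its charge on average, this view puts the partner's share at 32.9%, which gives 29.6% target.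

The second chemist, whose side I take, accepted this for west and south-west, expecting neither to beat north, but said that in south the partner does not wait for the feed. Saturday's first reading, with equal shares, has the partner falling at 0.487 h⁻¹. Taking substrates halfway through that interval, this yields τ, the partner's life against second substrate at its charge, a pseudo-first-order time, of 3.64 h. That is shorter than the feed: within one life, south has received 14.6% of its starting material. Letting starting material build steadily while the partner decays gives target as S times partner charge times τ, over feed time times second substrate: 12.8%, less than the first chemist's figure.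

The forecast named west as best, with south 16%, south-west 41%, west 42% and north 39.8%, holding that “Partner added gradually should do slightly better”.

The flasks give north 39.9%, south-west 31.0%, west 28.3% and south 10.9%, so north is best. South lies 2 percentage points below the τ reckoning and 19 points below the sharing figure. By the τ reckoning, the sharing view belongs to feeds shorter than τ, such as a feed of south over 2.50 h. But west ended 12 points below north, where both of us had expected them level.

    starting material + coupling partner + catalyst → catalyst + target (k = 9900 M⁻² h⁻¹)
    second substrate + coupling partner + catalyst → catalyst + second product (k = 4900 M⁻² h⁻¹)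
    2 starting material → homo dimer (k = 0.670 M⁻¹ h⁻¹)

North's target has come to rest, but the flask has not. North's partner stands at 0% at 40.0 h, and its target is 39.9% at 400 h. North's starting material is 20.1% at 40.0 h and 3.08% at 400 h. North's homo dimer, counted in starting material, is 39.9% at 40.0 h and 57.0% at 400 h. South's target is 10.9% at 400 h. At 40.0 h west held more homo dimer than north, at 56.1%.

In a flask like south with 0.46 M of second substrate, τ shrinks to 0.902 h, and the same reckoning gives 0.788% target. That flask gives 0.744%.

The runs come from a simulation for an exercise; the scatter is artificial.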